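The unit I reckon in is the millimolar-hour: partner concentration times time, the clock of a step that takes up partner. Substrate goes into partner in portions, mono adduct is wanted, and two earlier runs, oak and larch, are what I have.

| flask | substrate | partner | remark | time |
|---|---|---|---|---|
| oak | 39 mM (in portions, 3) | 80 mM | run made earlier; portions every 12 h |  |
| larch | 39 mM (in portions, 3) | 180 mM | run made earlier; portions every 12 h |  |
| flask | 39 mM (in portions, 3) | 120 mM | the portions of substrate follow each other after 12 h, the first at the start | 50 h |

| run | time / h | mono adduct / % |
|---|---|---|
| oak | 6.00 | 13 |
| oak | 12.0 | 21 |
| oak | 20.0 | 36 |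
| oak | 25.0 | 46 |
| oak | 30.0 | 55 |
| larch | 6.00 | 21 |
| larch | 12.0 | 20 |
| larch | 20.0 | 42 |
| larch | 25.0 | 52 |
| larch | 30.0 | 63 |

(standard deviation of a reading: 1.5 percentage points)

* equivalents of partner to substrate, everything else as given, that leave most mono adduct at 50 h
* the amount of mono adduct then, in percent of the substrate charged
* the amount of mono adduct with the amounts as given

- the analysis behind the earlier runs scatters by 1.5 percentage points, standard deviation
- a reading or a percentage of mono adduct counts all its forms, free or not

First instants: oak reads 13% of the charge at 6.00 h, so I take 39.0% of its first portion as reacted, assuming nothing has gone further yet. Middle: larch has more partner and, at 12.0 h, more time, so its clock stands at 4.50 oak clocks. That leaves 10.8% of the larch portion. Yet larch mono adduct reads flat, 21% then 20%, so I take making and loss to balance there, as far as such scattered readings show it.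

In a plain chain both rates carry partner. Divide one by the other and partner and time drop out: loss over making equals partner-free arithmetic, the loss ratio times mono adduct over substrate. The loss ratio, the selectivity factor, is the loss constant over the making constant, and the flat larch readings give 0.180.

End: 6.00 h after its last portion, my clock puts larch at about 11.0% of the charge as substrate, against a reading of 63% of mono adduct. Loss over making then comes to 1.04, so mono adduct should stall. Instead it climbs from 52% to 63%. I read this as part of what is counted standing beyond partner's reach, and I put the new flask above 63% at 50 h.

The forecast says “The readings fit a consecutive scheme” and gives 62%, with a best of 69% at 2 equiv.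

The flask gives 68.6%, with a best of 69.3% at 2.57 equiv.

    substrate + partner → mono adduct (k = 0.0250 M⁻¹ min⁻¹)
    substrate + partner → other mono adduct (k = 0.00150 M⁻¹ min⁻¹)
    partner + mono adduct → double product (k = 0.00480 M⁻¹ min⁻¹)
    partner + other mono adduct → double product (k = 0.0720 M⁻¹ min⁻¹)
    substrate ⇌ dormant form (K = 4.60, k = 2.50 × 10⁻⁴ min⁻¹)
    crystals ⇌ mono adduct, rate k6*(cs6 - [mono adduct]) while solid is left; crystals form when [mono adduct] > cs6 (solubility = 4.50 mM, k = 0.0110 min⁻¹)

Partner reaches dissolved mono adduct. At 50.0 h the flask holds 68.6% of the charge as mono adduct, crystals counted, and 57.2% of the charge as crystals, so 11.4% is dissolved, against 1.10% of substrate. The loss ratio then gives 1.86 for loss over making, and the run's partner use gives 1.98. The neighbour with 9.8 mM of substrate has 0% crystals, so its ratio is 14.6, and double product holds 59.0%, more than any other species there. Saturation of mono adduct and the length of the run together are part of the reason that the flask keeps 68.6%: without saturation it gives 42.2%, and ten times as long leaves 2.29%.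

Readings and results are simulated for substances that don't exist.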